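A direct plan would make the oxirane first and the benzene ring last. Sonogashira coupling would give enynol A1, then Sharpless epoxidation with isovalerylation in the same flask and desilylation would give epoxy alkyne A2. A Dötz benzannulation of A2 with chromium carbene A3 would then give phenol A4, and tigloylation would finish.
Its weakest points would be:
- The benzannulation would spend the enantioenriched epoxide in a stoichiometric zerovalent-chromium reaction with competing furan and cyclobutenone channels, and with a Lewis-acidic metal next to a tertiary epoxide.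
- The epoxidation of a 2-alkynyl allylic alcohol would leave the only stereocentre to an analogy with methallyl alcohol, and the product could not be purified before acylation.
- The passage through free phenol A4 would place a hydroxyl ortho to the benzylic epoxide, which it could open (5-exo) during demetalation, chromatography or acylation.
Four of its six steps would go into the two small annulation partners.

**Plan of the new route.** The oxirane carbon C2 carries, besides its ring oxygen and the aryl carbon, two CH2–O arms: the ring CH2 and the exocyclic CH2 of the isovalerate. It is therefore a 2-arylglycerol carbon, and the two arms become identical when tied through one oxygen in a 3-aryloxetan-3-ol. The retrosynthesis cuts the isovalerate C–O bond, then the oxirane O–CH2 bond (to a bromohydrin), then reconnects Br–CH2 and CH2–OH into the oxetane, and last cuts the aryl–C bond (aryllithium + oxetan-3-one). The benzene ring is bought, the oxetane is attached intact, and the oxirane arises last by enantioselective ring contraction. There is no benzannulation, no chromium and no enynol epoxidation. The phenol is tigloylated before any epoxide exists, so no free ortho-hydroxyphenyl epoxide occurs.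

Key step: step 4

Remark: the sense of induction of the squaramide for an aryl/silyloxy pair at the oxetane C3 cannot be derived with certainty. The route is written for the catalyst enantiomer that gives (S)-9; a first run would show which one that is. 4-Methoxy-3-methylphenol and oxetan-3-one are taken as commercial.

Step 1
Reactants: 1 4-methoxy-3-methylphenol
Product: 2 2-bromo-4-methoxy-5-methylphenol
Conditions: NBS (1.0 equiv), MeCN, −20 to 0 °C
Reagents that add atoms: N-bromosuccinimide, O=C1CCC(=O)N1Br
Why: Electrophilic aromatic bromination, in which the hydroxyl is the strongest director, its para position is blocked by OMe, and of its two ortho positions only the one para to the methyl group is unflanked.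

Step 2
Reactants: 2 2-bromo-4-methoxy-5-methylphenol; 3 oxetan-3-one
Product: 5 3-(2-hydroxy-5-methoxy-4-methylphenyl)oxetan-3-ol, via dilithiated phenolate 4 (not isolated)
Conditions: n-BuLi (2.2 equiv), Et2O, −78 to 0 °C; 3 (1.3 equiv), THF, −78 °C to rt; aq NH4Cl
Reagents that add atoms: none
Why: Deprotonation followed by bromine–lithium exchange gives the ortho-lithiated lithium phenolate, which adds to the strained, unhindered ketone (aryllithium 1,2-addition to oxetan-3-one) without any protecting group and without forming a stereocentre.

Step 3
Reactants: 5 3-(2-hydroxy-5-methoxy-4-methylphenyl)oxetan-3-ol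
Product: 7 4-methoxy-5-methyl-2-[3-[(trimethylsilyl)oxy]oxetan-3-yl]phenyl (2E)-2-methylbut-2-enoate, via oxetanol tiglate 6 (not isolated)
Conditions: tigloyl chloride (1.05 equiv), pyridine, CH2Cl2, −20 to 0 °C; then N-(trimethylsilyl)imidazole (1.5 equiv), 0 °C to rt
Reagents that add atoms: (2E)-2-methylbut-2-enoyl chloride, C/C=C(\C)C(=O)Cl; N-(trimethylsilyl)imidazole, C[Si](C)(C)n1ccnc1
Why: Chemoselective acylation of the acidic, unhindered phenol by the acylpyridinium ion (the tertiary oxetanol is inert without a stronger acyl-transfer catalyst, and pyridine is too weak a base to deconjugate the enoyl chloride), followed by neutral silylation of the tertiary hydroxyl, which removes the only O–H that would make HBr in step 4 and blocks acyl transfer to that oxygen.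

Step 4
Reactants: 7 4-methoxy-5-methyl-2-[3-[(trimethylsilyl)oxy]oxetan-3-yl]phenyl (2E)-2-methylbut-2-enoate
Product: 9 2-[(2S)-1-bromo-2,3-dihydroxypropan-2-yl]-4-methoxy-5-methylphenyl (2E)-2-methylbut-2-enoate, via bis-silyl ether bromide 8 (not isolated)
Conditions: Me3SiBr (1.5 equiv), 3-{[3,5-bis(trifluoromethyl)phenyl]amino}-4-({3,3-dimethyl-1-oxo-1-[2-(phenanthren-9-yl)pyrrolidin-1-yl]butan-2-yl}amino)cyclobut-3-ene-1,2-dione (5 mol%; the unlike diastereomer, as the single enantiomer that delivers (S)-9), t-BuOMe, −78 °C; then 1 M HCl, THF, 0 °C
Reagents that add atoms: bromotrimethylsilane, C[Si](C)(C)Br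
Why: The squaramide binds the bromide of Me3SiBr through its two N–H bonds and so raises the Lewis acidity of silicon; Me3Si+ passes to the oxetane oxygen, and the catalyst-bound bromide attacks one of the two enantiotopic ring CH2 carbons of the silyloxonium ion in an SN2 step that cleaves that C–O bond and releases the strain of the four-membered ring. The closest known reaction type is the hydrogen-bond-donor-catalysed enantioselective addition of Me3SiBr to 3-substituted and 3,3-disubstituted oxetanes, which gives 1,3-bromohydrin silyl ethers. No ring is closed here: the step opens the oxetane and stores in CH2Br the leaving group by which the oxirane, the last ring of the target, closes in step 5 in the 3-exo-tet mode, so that steps 4 and 5 together are a ring contraction. The one stereocentre is the former oxetane C3; no bond to it is made or broken, and its configuration, (S) in 8 and 9, follows only from which CH2–O bond is cut, which the chiral ion pair decides (catalyst control). The step needs selectivity between two constitutionally identical CH2 groups and a slow uncatalysed opening; the unlike C3 substituents (a flat aryl ring that can stack on the phenanthryl group of the catalyst against a globular Me3SiO group) should secure the first and the absence of any O–H the second, while the tigloyl ester keeps the phenol oxygen from opening the ring and the meta-methoxy, ortho-acyloxy pattern disfavours benzylic ionisation. Aqueous acid then cleaves both silyl ethers to diol 9, at which the enantiomeric purity can be assayed and, if 9 crystallises, raised.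

Step 5
Reactants: 9 2-[(2S)-1-bromo-2,3-dihydroxypropan-2-yl]-4-methoxy-5-methylphenyl (2E)-2-methylbut-2-enoate
Product: 10 2-[(2S)-2-(hydroxymethyl)oxiran-2-yl]-4-methoxy-5-methylphenyl (2E)-2-methylbut-2-enoate
Conditions: Ag2O (1.5 equiv), 4 Å MS, THF, rt, dark
Reagents that add atoms: none
Why: Silver-assisted halohydrin cyclisation, in which Ag2O polarises the C–Br bond and takes up HBr as AgBr so that the neutral tertiary hydroxyl closes the oxirane by 3-exo-tet displacement at CH2 without an alkoxide that could take the tigloyl group from the neighbouring aryl ester; no bond at the stereocentre is touched, and the slower 4-exo closure by the primary hydroxyl would only return recyclable oxetanol 6.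

Step 6
Reactants: 10 2-[(2S)-2-(hydroxymethyl)oxiran-2-yl]-4-methoxy-5-methylphenyl (2E)-2-methylbut-2-enoate
Product: 11 [(2R)-2-[5-methoxy-4-methyl-2-[(2E)-2-methylbut-2-enoyl]oxyphenyl]oxiran-2-yl]methyl 3-methylbutanoate
Conditions: isovaleric anhydride (1.3 equiv), Et3N, 4-(dimethylamino)pyridine (5 mol%), CH2Cl2, −20 to 0 °C
Reagents that add atoms: 3-methylbutanoic anhydride, CC(C)CC(=O)OC(=O)CC(C)C
Why: Acyl-transfer-catalysed esterification of the unhindered primary alcohol by the anhydride in a cold, chloride-free, non-acidic medium that spares the tertiary benzylic epoxide and the aryl tiglate; the Payne rearrangement open to 10 is degenerate and returns the same enantiomer, so the configuration is not at risk (the descriptor changes from S to R only through the priority change on acylation).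

**Compound list**

1 | 4-methoxy-3-methylphenol | COc1ccc(O)cc1C | starting material
2 | 2-bromo-4-methoxy-5-methylphenol | COc1cc(Br)c(O)cc1C | intermediate
3 | oxetan-3-one | O=C1COC1 | starting material
4 | lithium 2-lithio-4-methoxy-5-methylphenolate | COc1cc([Li])c(O[Li])cc1C | intermediate
5 | 3-(2-hydroxy-5-methoxy-4-methylphenyl)oxetan-3-ol | COc1cc(C2(O)COC2)c(O)cc1C | intermediate
6 | 2-(3-hydroxyoxetan-3-yl)-4-methoxy-5-methylphenyl (2E)-2-methylbut-2-enoate | C/C=C(\C)C(=O)Oc1cc(C)c(OC)cc1C1(O)COC1 | intermediate
7 | 4-methoxy-5-methyl-2-[3-[(trimethylsilyl)oxy]oxetan-3-yl]phenyl (2E)-2-methylbut-2-enoate | C/C=C(\C)C(=O)Oc1cc(C)c(OC)cc1C1(O[Si](C)(C)C)COC1 | intermediate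
8 | 2-[(2S)-1-bromo-2,3-bis[(trimethylsilyl)oxy]propan-2-yl]-4-methoxy-5-methylphenyl (2E)-2-methylbut-2-enoate | C/C=C(\C)C(=O)Oc1cc(C)c(OC)cc1[C@](O[Si](C)(C)C)(CO[Si](C)(C)C)CBr | intermediate
9 | 2-[(2S)-1-bromo-2,3-dihydroxypropan-2-yl]-4-methoxy-5-methylphenyl (2E)-2-methylbut-2-enoate | C/C=C(\C)C(=O)Oc1cc(C)c(OC)cc1[C@](O)(CO)CBr | intermediate
10 | 2-[(2S)-2-(hydroxymethyl)oxiran-2-yl]-4-methoxy-5-methylphenyl (2E)-2-methylbut-2-enoate | C/C=C(\C)C(=O)Oc1cc(C)c(OC)cc1[C@]1(CO)CO1 | intermediate
11 | [(2R)-2-[5-methoxy-4-methyl-2-[(2E)-2-methylbut-2-enoyl]oxyphenyl]oxiran-2-yl]methyl 3-methylbutanoate | C/C=C(\C)C(=O)Oc1cc(C)c(OC)cc1[C@]1(COC(=O)CC(C)C)CO1 | target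

**Count and risks**

Total step count: 6. Longest linear sequence: 6 steps (1 to 11).

Steps most likely to fail:

1. Step 4. The discrimination between the two enantiotopic CH2–O bonds may be weak for an aryl/silyloxy pair, or traces of HBr may open the oxetane without the catalyst, so that 9 forms with low enantiomeric purity. The fallback sets out from 2 and comes back at 10; it sets the stereocentre on an alkene instead of an oxetane. Bromophenol 2 would be acylated with tigloyl chloride and pyridine to 2-bromo-4-methoxy-5-methylphenyl (2E)-2-methylbut-2-enoate F1. Stille coupling of F1 with 2-(tributylstannyl)prop-2-en-1-ol (Pd(PPh3)4, CuI, DMF, 60 °C) would give 2-(3-hydroxyprop-1-en-2-yl)-4-methoxy-5-methylphenyl (2E)-2-methylbut-2-enoate F2. Sharpless asymmetric epoxidation of this 2-arylallyl alcohol (Ti(OiPr)4, L-(+)-diethyl tartrate, t-BuOOH, 4 Å MS, CH2Cl2, −20 °C) should deliver oxygen to the face that gives (S)-epoxy alcohol 10, from which step 6 follows.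

2. Step 2. Bromine–lithium exchange on the electron-rich lithium phenolate may stay incomplete, the dianion may aggregate and react sluggishly, or it may deprotonate oxetan-3-one instead of adding to it; each of these returns debrominated phenol. The fallback sets out from 2 and comes back at 5. Benzylation of 2 (BnBr, K2CO3, acetone) would give 1-(benzyloxy)-2-bromo-4-methoxy-5-methylbenzene F3. Exchange with one equivalent of n-BuLi in THF at −78 °C and addition to 3 would give 3-[2-(benzyloxy)-5-methoxy-4-methylphenyl]oxetan-3-ol F4. Hydrogenolysis (H2, Pd/C, EtOAc) would then release 5.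

3. Step 5. The silver-assisted displacement at the neopentyl-type CH2Br may be slow, the primary hydroxyl may close back to the oxetane, or the tigloyl group may migrate to a free hydroxyl. The fallback sets out from 9 and comes back at 11; it reverses the order of esterification and ring closure. The primary hydroxyl of 9 would first be acylated (isovaleryl chloride, 2,4,6-collidine, CH2Cl2, −20 °C) to (2S)-3-bromo-2-hydroxy-2-[5-methoxy-4-methyl-2-[(2E)-2-methylbut-2-enoyl]oxyphenyl]propyl 3-methylbutanoate F5. With no primary hydroxyl left to compete, the tertiary hydroxyl would be closed onto CH2Br with powdered K2CO3 in MeCN at 0 °C, giving 11 directly.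

**Further compounds**

F1 | step 4 | 2-bromo-4-methoxy-5-methylphenyl (2E)-2-methylbut-2-enoate | C/C=C(\C)C(=O)Oc1cc(C)c(OC)cc1Br
F2 | step 4 | 2-(3-hydroxyprop-1-en-2-yl)-4-methoxy-5-methylphenyl (2E)-2-methylbut-2-enoate | C/C=C(\C)C(=O)Oc1cc(C)c(OC)cc1C(=C)CO
F3 | step 2 | 1-(benzyloxy)-2-bromo-4-methoxy-5-methylbenzene | COc1cc(Br)c(OCc2ccccc2)cc1C
F4 | step 2 | 3-[2-(benzyloxy)-5-methoxy-4-methylphenyl]oxetan-3-ol | COc1cc(C2(O)COC2)c(OCc2ccccc2)cc1C
F5 | step 5 | (2S)-3-bromo-2-hydroxy-2-[5-methoxy-4-methyl-2-[(2E)-2-methylbut-2-enoyl]oxyphenyl]propyl 3-methylbutanoate | C/C=C(\C)C(=O)Oc1cc(C)c(OC)cc1[C@](O)(COC(=O)CC(C)C)CBr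
A1 | direct plan | 2-methylidene-4-(trimethylsilyl)but-3-yn-1-ol | OCC(=C)C#C[Si](C)(C)C
A2 | direct plan | [(2R)-2-ethynyloxiran-2-yl]methyl 3-methylbutanoate | C#C[C@]1(COC(=O)CC(C)C)CO1
A3 | direct plan | pentacarbonyl[methoxy(prop-1-en-2-yl)carbene]chromium | COC(C(C)=C)=[Cr](=C=O)(=C=O)(=C=O)(=C=O)=C=O
A4 | direct plan | [(2R)-2-(2-hydroxy-5-methoxy-4-methylphenyl)oxiran-2-yl]methyl 3-methylbutanoate | Cc1cc(O)c(cc1OC)[C@]1(COC(=O)CC(C)C)CO1
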